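**The question.** Count target per side product. The set-ups share one charge and differ in how it meets.

| flask | substrate | reagent | remark | time |
|---|---|---|---|---|
| west | 0.30 M | 0.21 M | run made earlier |  |
| south-west | 0.15 M | 0.21 M | run made earlier |  |
| south-east | 0.22 M | 0.21 M | run made earlier |  |
| north | 0.30 M | 0.10 M | run made earlier |  |
| grey | 0.30 M | 0.210 M | a closed flask charged with all of it at once and left for 50 h | 50 h |
| teal | 0.30 M (fed, over 25.0 h) | 0.210 M | all but substrate at the start; substrate goes in evenly over 25.0 h, the run ends at 50 h | 50 h |
| violet | 0.30 M | 0.210 M | a single well-mixed tank run continuously and read at steady state, 50 h in it on average |  |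
| red | 0.30 M | 0.210 M (fed, over 25.0 h) | all but reagent at the start; reagent goes in evenly over 25.0 h, the run ends at 50 h | 50 h |

- west (time / h: target / %, side product / %): 2.00: 0.7, 0.2; 6.00: 7.2, 0.1; 10.0: 17.8, 0.1; 15.0: 29.7, 0.3; 25.0: 45.4, 1.8; 30.0: 50.8, 1.1
- south-west (time / h: target / %, side product / %): 5.00: 6.2, 0; 8.00: 14.0, 0; 12.0: 25.3, 0.4; 20.0: 45.3, 1.6; 40.0: 73.9, 1.2; 60.0: 85.3, 1.8
- south-east (time / h: target / %, side product / %): 5.00: 6.3, 0.1; 8.00: 13.6, 0.7; 12.0: 24.6, 0.8; 20.0: 41.8, 1.0; 40.0: 65.0, 1.8; 60.0: 76.3, 2.3
- north (time / h: target / %, side product / %): 12.0: 13.9, 0.3; 25.0: 24.7, 0; 40.0: 30.6, 0.5; 50.0: 32.7, 1.3; 60.0: 32.8, 0.6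

(each reading ± 0.5 percentage points)

- a species is counted by the substrate in it: one side product counts as two
- the stated concentrations are those of everything mixed, before any reaction; amounts are the same in each set-up
- the earlier runs were read with a standard deviation of 0.5 percentage points
- the feed brings no volume worth counting
- the earlier runs were made in a closed, stirred flask

- the set-up with the highest share of target in all that became target or side product, at the outlet or at the end ("none" if the first two lie within 2 percentage points) (grey / teal / violet / red / none)
- share of target in all that became target or side product, at the outlet or at the end, grey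
- share of target in all that became target or side product, at the outlet or at the end, teal
- share of target in all that became target or side product, at the outlet or at the end, violet
- share of target in all that became target or side product, at the outlet or at the end, red

**The count.** The last two readings of each earlier run add up to 462% of target and 11.9% of side product. That gives a reading of 38.8 for the turnover count, the target made per side product, both counted by substrate. The asked share, the selectivity, is the count over the count plus one, so it reads 97.5%. The scatter of the pooled side product, 1.4 percentage points, spreads that share from 97.2% to 97.8%.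

**One number?** Run by run the count reads 33.2 in west, 53.1 in south-west, 34.5 in south-east and 34.5 in north. South-west stands higher than the others, but its side product lies 1.1 points below the pooled expectation, with a scatter of 0.71 points. So these readings show no second number. Counts from 33.2 to 53.1 span 1.1 points of share, less than the margin of 2 points, so the count says none.

**The forecast.** It gives grey 97.5%, teal 98%, violet 98.2% and red 97.6%, best none: “The top two almost surely lie within 2 points”. The count gives one share for every set-up, whereas the forecast spreads them.

**The flasks.** Grey gives 96.8%, teal 96.3%, violet 97.9% and red 98.0%, best none.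

    substrate ⇌ intermediate A (K = 1.80, k = 0.230 h⁻¹)
    reagent + intermediate B ⇌ intermediate C (K = 7.50 M⁻¹, k = 0.520 M⁻¹ h⁻¹)
    intermediate B → target (k = 0.200 h⁻¹)
    substrate + intermediate C → side product (k = 0.120 M⁻¹ h⁻¹)
    reagent + intermediate A → intermediate B (k = 0.760 M⁻¹ h⁻¹)

**The neighbour.** At 50.0 h the count stands at 30.0 in grey and 48.1 in red, against the reading of 38.8. A neighbour of red, charged with c(reagent) = 0.13 M and otherwise held, ends with 38.9% target, so the reading of 38.8 puts its side product at 1.00%; it ends with 0.573%. Its count of 67.9 is higher than red's and higher than the reading, and its share is 98.5%.

(The earlier runs and the new flask were computed with constants of no real substance; noise was put on by code.)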